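Labdane numbering (ring A: C1–C5, C10; ring B: C5–C10). Everything rests on the C9–C10 bond of ring B. Because C8 carries the C17 carboxyl between C7 and C9, the C7=C8 enoate can be traded for an isomeric C8=C9 enoate whose β-carbon is C9, while quaternary C10 is the Markovnikov carbon of a ring A alkene: two acceptor-type carbons. Metal-hydride H-atom transfer reverses the polarity of C10, and one cobalt-catalysed cycloisomerisation closes ring B, sets C10 and C9 and returns H• from C7, so that the C7=C8 enoate emerges directly. The precursor is a monocyclic isomer of the product: an (S)-2,6,6-trimethylcyclohex-2-enyl ring tied through C6–C7 to a (Z)-enoate bearing the (S)-citronellol chain.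

Key step: step 9

Remark: the given SMILES corresponds to the normal labdane series (5S,9R,10S,13S). Compounds 1, 3, 8 and 10 are taken as catalogue compounds.

Step 1
Reactants: 1 2,4,4-trimethylcyclohex-2-en-1-one
Product: 2 (1R)-2,4,4-trimethylcyclohex-2-en-1-ol
Conditions: (S)-Me-CBS oxazaborolidine (15 mol %), BH3·SMe2, THF, −20 °C; MeOH, aqueous work-up
Reagents that add atoms: none
Why: Corey–Bakshi–Shibata reduction, in which the methyl-bearing sp2 carbon acts as the large flank and the ring CH2 as the small flank of the carbonyl, so the (S)-catalyst should give the (R)-carbinol by 1,2-reduction.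

Step 2
Reactants: 2 (1R)-2,4,4-trimethylcyclohex-2-en-1-ol; 3 triethyl orthoacetate
Product: 5 ethyl 2-[(1S)-2,6,6-trimethylcyclohex-2-en-1-yl]acetate, via ketene acetal 4 (not isolated)
Conditions: 3 (excess), EtCO2H (cat.), 140 °C, EtOH distilled off
Reagents that add atoms: none
Why: Johnson–Claisen rearrangement, in which the suprafacial [3,3] shift of 4 trades the C1–O stereocentre for the C5–C6 bond on the same ring face (1,3-chirality transfer, sets C5) and moves the alkene to C1=C10.

Step 3
Reactants: 5 ethyl 2-[(1S)-2,6,6-trimethylcyclohex-2-en-1-yl]acetate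
Product: 6 2-[(1S)-2,6,6-trimethylcyclohex-2-en-1-yl]ethan-1-ol
Conditions: LiAlH4, Et2O, 0 °C; Fieser work-up
Reagents that add atoms: none
Why: Hydride reduction of an ester to the primary alcohol, which leaves the isolated trisubstituted alkene and C5 untouched.

Step 4
Reactants: 6 2-[(1S)-2,6,6-trimethylcyclohex-2-en-1-yl]ethan-1-ol
Product: 7 (6S)-6-(2-iodoethyl)-1,5,5-trimethylcyclohex-1-ene
Conditions: I2, PPh3, imidazole, CH2Cl2, 0 °C to rt
Reagents that add atoms: iodine, II
Why: Appel-type (Garegg–Samuelsson) iodination, an SN2 displacement of the alkoxyphosphonium ion at an unhindered primary carbon.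

Step 5
Reactants: 7 (6S)-6-(2-iodoethyl)-1,5,5-trimethylcyclohex-1-ene; 8 methyl 2-[bis(2,2,2-trifluoroethoxy)phosphoryl]acetate
Product: 9 methyl 2-[bis(2,2,2-trifluoroethoxy)phosphoryl]-4-[(1S)-2,6,6-trimethylcyclohex-2-en-1-yl]butanoate (C8 epimers)
Conditions: 8 (slight excess), NaH, DMF, 0 °C; then 7, 50 °C
Reagents that add atoms: none
Why: SN2 alkylation of a stabilised phosphonoacetate anion makes the C7–C8 bond, and the new C8 centre forms as a mixture that step 8 erases.

Step 6
Reactants: 10 (S)-citronellol, (3S)-3,7-dimethyloct-6-en-1-ol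
Product: 11 (S)-citronellyl tert-butyldimethylsilyl ether
Conditions: TBSCl, imidazole, CH2Cl2, rt
Reagents that add atoms: tert-butyldimethylsilyl chloride, CC(C)(C)[Si](C)(C)Cl
Why: Standard silylation of a primary alcohol; C13 comes from the chiral pool and is not touched.

Step 7
Reactants: 11 (S)-citronellyl tert-butyldimethylsilyl ether
Product: 13 (4S)-6-[(tert-butyldimethylsilyl)oxy]-4-methylhexanal, via ozonide 12 (not isolated)
Conditions: O3, CH2Cl2, −78 °C; then Me2S, −78 °C to rt
Reagents that add atoms: ozone, [O-][O+]=O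
Why: Ozonolysis with reductive work-up (Criegee mechanism) cleaves the isopropylidene end and exposes the future C9 as an aldehyde.

Step 8
Reactants: 9 methyl 2-[bis(2,2,2-trifluoroethoxy)phosphoryl]-4-[(1S)-2,6,6-trimethylcyclohex-2-en-1-yl]butanoate; 13 (4S)-6-[(tert-butyldimethylsilyl)oxy]-4-methylhexanal
Product: 14 methyl (2Z,6S)-8-[(tert-butyldimethylsilyl)oxy]-6-methyl-2-{2-[(1S)-2,6,6-trimethylcyclohex-2-en-1-yl]ethyl}oct-2-enoate
Conditions: 9, KHMDS, 18-crown-6, THF, −78 °C; then 13
Reagents that add atoms: none
Why: Still–Gennari variant of the Horner–Wadsworth–Emmons olefination, in which the electron-poor phosphonate and the dissociated potassium ion make elimination from the kinetic adduct fast, so C11 should end cis to the ester (Z).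

Step 9
Reactants: 14 methyl (2Z,6S)-8-[(tert-butyldimethylsilyl)oxy]-6-methyl-2-{2-[(1S)-2,6,6-trimethylcyclohex-2-en-1-yl]ethyl}oct-2-enoate
Product: 15 methyl (5S,9R,10S,13S)-15-[(tert-butyldimethylsilyl)oxy]labd-7-en-17-oate
Conditions: Co(III)(salen)Cl [salen = N,N'-bis(3,5-di-tert-butylsalicylidene)ethylenediamine dianion] (10 mol %), PhSiH3 (20 mol %), degassed benzene (0.01 M), rt to 50 °C
Reagents that add atoms: none
Why: Proposed new method: the Co(III)–H formed from the salen complex and the silane should transfer H• to C1 of the electron-rich ring alkene (MHAT), making the Markovnikov carbon C10 a nucleophilic tertiary radical that adds to the enoate β-carbon C9, after which Co(II) takes H• back from C7 of the tertiary α-ester radical at C8, so the C7=C8 enoate and the Co–H are regenerated and 14 is simply isomerised to 15. The closest known reaction types are the cobalt-salen MHAT cycloisomerisation of unactivated 1,6-dienes (5-exo), the iron-mediated reductive MHAT Giese cyclisation, and H• abstraction from methacrylate-type radicals by Co(II) in catalytic chain transfer; their combination in a closure onto a trisubstituted enoate that builds a quaternary carbon has not been shown. Ring B closes in the 6-endo-trig mode, the 5-exo attack at C8 being disfavoured by polarity (α-carbon) and by the full substitution of C8. C10 is controlled by C5: with the C5 tether equatorial on the ring A chair, C9 arrives on the α face, which is also the face free of the axial C4 methyl group, so the C10 methyl ends β and the decalin trans, as in the second closure of radical polyene cascades that pass through the same type of radical. C9 is controlled by the Z geometry of 14: in the chair-like transition state the substituent trans to C7 (C11) becomes equatorial, which places H9 on the α face. The step needs HAT to the donor alkene rather than to the hindered enoate (the selectivity on which all MHAT Giese couplings rest) and H• return from the accessible C7 methylene rather than from the shielded C9–H or, earlier, from C5–H of the C10 radical, and high dilution keeps Co(II) low to favour cyclisation over that back transfer.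

Step 10
Reactants: 15 methyl (5S,9R,10S,13S)-15-[(tert-butyldimethylsilyl)oxy]labd-7-en-17-oate
Product: 16 (5S,9R,10S,13S)-15-[(tert-butyldimethylsilyl)oxy]labd-7-en-17-oic acid
Conditions: LiOH, THF/MeOH/H2O, 60 °C; then 1 M HCl, 0 °C
Reagents that add atoms: lithium hydroxide, [Li+].[OH-]
Why: Saponification of the conjugated methyl ester, in which C9–H is not acidic so no stereocentre is at risk, and any silyl ether lost here converges in step 11.

Step 11
Reactants: 16 (5S,9R,10S,13S)-15-[(tert-butyldimethylsilyl)oxy]labd-7-en-17-oic acid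
Product: 18 (5S,9R,10S,13S)-15-(formyloxy)labd-7-en-17-oic acid (target), via hydroxy acid 17 (not isolated)
Conditions: HCO2H (98 %), 40 °C; evaporation
Reagents that add atoms: formic acid, O=CO
Why: Acidolysis of the primary silyl ether followed by Fischer-type formylation of the freed alcohol in neat formic acid, conditions the conjugated acid should survive unchanged.

Compound list
1 | 2,4,4-trimethylcyclohex-2-en-1-one | CC1=CC(C)(C)CCC1=O | starting material
2 | (1R)-2,4,4-trimethylcyclohex-2-en-1-ol | O[C@@H]1CCC(C)(C)C=C1C | intermediate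
3 | triethyl orthoacetate | CCOC(C)(OCC)OCC | starting material
4 | 1-ethoxyvinyl ether of 2 (ketene acetal, not isolated) | C=C(OCC)O[C@@H]1CCC(C)(C)C=C1C | intermediate
5 | ethyl 2-[(1S)-2,6,6-trimethylcyclohex-2-en-1-yl]acetate | CCOC(=O)C[C@H]1C(C)(C)CCC=C1C | intermediate
6 | 2-[(1S)-2,6,6-trimethylcyclohex-2-en-1-yl]ethan-1-ol | OCC[C@H]1C(C)(C)CCC=C1C | intermediate
7 | (6S)-6-(2-iodoethyl)-1,5,5-trimethylcyclohex-1-ene | ICC[C@H]1C(C)(C)CCC=C1C | intermediate
8 | methyl 2-[bis(2,2,2-trifluoroethoxy)phosphoryl]acetate | COC(=O)CP(=O)(OCC(F)(F)F)OCC(F)(F)F | starting material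
9 | methyl 2-[bis(2,2,2-trifluoroethoxy)phosphoryl]-4-[(1S)-2,6,6-trimethylcyclohex-2-en-1-yl]butanoate (C8 epimers) | COC(=O)C(CC[C@H]1C(C)(C)CCC=C1C)P(=O)(OCC(F)(F)F)OCC(F)(F)F | intermediate
10 | (S)-citronellol | C[C@@H](CCC=C(C)C)CCO | starting material
11 | (S)-citronellyl tert-butyldimethylsilyl ether | C[C@@H](CCC=C(C)C)CCO[Si](C)(C)C(C)(C)C | intermediate
12 | secondary ozonide of 11 (1,2,4-trioxolane, not isolated) | CC1(C)OOC(CC[C@H](C)CCO[Si](C)(C)C(C)(C)C)O1 | intermediate
13 | (4S)-6-[(tert-butyldimethylsilyl)oxy]-4-methylhexanal | O=CCC[C@H](C)CCO[Si](C)(C)C(C)(C)C | intermediate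
14 | methyl (2Z,6S)-8-[(tert-butyldimethylsilyl)oxy]-6-methyl-2-{2-[(1S)-2,6,6-trimethylcyclohex-2-en-1-yl]ethyl}oct-2-enoate | COC(=O)/C(CC[C@H]1C(C)(C)CCC=C1C)=C\CC[C@H](C)CCO[Si](C)(C)C(C)(C)C | intermediate
15 | methyl (5S,9R,10S,13S)-15-[(tert-butyldimethylsilyl)oxy]labd-7-en-17-oate | C[C@H](CCO[Si](C)(C)C(C)(C)C)CC[C@H]1C(C(=O)OC)=CC[C@H]2C(C)(C)CCC[C@]12C | intermediate
16 | (5S,9R,10S,13S)-15-[(tert-butyldimethylsilyl)oxy]labd-7-en-17-oic acid | C[C@H](CCO[Si](C)(C)C(C)(C)C)CC[C@H]1C(C(=O)O)=CC[C@H]2C(C)(C)CCC[C@]12C | intermediate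
17 | (5S,9R,10S,13S)-15-hydroxylabd-7-en-17-oic acid (not isolated) | C[C@H](CCO)CC[C@H]1C(C(=O)O)=CC[C@H]2C(C)(C)CCC[C@]12C | intermediate
18 | (5S,9R,10S,13S)-15-(formyloxy)labd-7-en-17-oic acid = (1R,4aS,8aS)-1-[(3S)-5-(formyloxy)-3-methylpentyl]-5,5,8a-trimethyl-1,4,4a,5,6,7,8,8a-octahydronaphthalene-2-carboxylic acid | C[C@H](CCOC=O)CC[C@H]1C(C(=O)O)=CC[C@H]2C(C)(C)CCC[C@]12C | target

Total step count: 11. Longest linear sequence: 9 (steps 1–5 and 8–11).

Steps most likely to fail

Step 9. The C10 radical may hand H• back to cobalt faster than it cyclises. The ring alkene would then merely migrate, in the worst case into the tetrasubstituted C5=C10 position with loss of the C5 stereocentre. Alternatively, HAT to the trisubstituted donor alkene may be too slow for turnover. The fallback uses known chemistry, sets out from 14 and comes back at 15. A reductive MHAT Giese cyclisation (Fe(acac)3, stoichiometric PhSiH3, EtOH, 60 °C) passes through the same chair-like 6-endo closure. Here the α-ester radical is reduced and protonated, which should give methyl 15-[(tert-butyldimethylsilyl)oxy]labdan-17-oate F1 as C8 epimers. Enolisation with LDA and trapping with PhSeBr gives the 8-phenylselanyl ester F2. H2O2 oxidises this to the selenoxide F3, whose syn elimination toward the accessible C7 methylene gives 15.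

Step 8. The bulky α-substituent of 9 may slow the elimination and make the addition reversible. This would erode the kinetic Z selectivity, and the E isomer would feed the 9-epi series in step 9. The fallback sets out from 8, 13 and 7 and comes back at 14, making the C7–C8 bond by stereoretentive cross-coupling instead of alkylation. Monobromination of 8 (NaH, then NBS, THF) gives methyl 2-bromo-2-[bis(2,2,2-trifluoroethoxy)phosphoryl]acetate F4. Its olefination with 13 (t-BuOK, 18-crown-6, THF, −78 °C) gives methyl (2E,6S)-2-bromo-8-[(tert-butyldimethylsilyl)oxy]-6-methyloct-2-enoate F5, whose geometric isomers can be separated. Zinc insertion into 7 (Zn, LiCl, THF) gives 2-[(1S)-2,6,6-trimethylcyclohex-2-en-1-yl]ethylzinc iodide F6. Negishi coupling of F5 with F6 (PdCl2(dppf), THF) gives 14 with retention of geometry.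

Step 2. The new bond is made next to the quaternary C4, so the rearrangement may be slow. Acid-promoted ionisation of the allylic alcohol (loss of enantiopurity, dehydration) may then compete. The fallback sets out from 1 and comes back at 6, replacing the sigmatropic shift with an anti-SN2' allylic substitution. Reduction of 1 with the (R)-CBS catalyst gives (1S)-2,4,4-trimethylcyclohex-2-en-1-ol F7. Esterification with picolinic acid (DCC, DMAP) gives the picolinate F8. Vinylmagnesium bromide with CuBr·SMe2 displaces it at C5 anti to the leaving group and gives (6S)-6-ethenyl-1,5,5-trimethylcyclohex-1-ene F9. Chemoselective hydroboration of the vinyl group (9-BBN; NaOH, H2O2) gives 6.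

Further compounds
F1 | step 9 | methyl 15-[(tert-butyldimethylsilyl)oxy]labdan-17-oate (normal series, 13S, C8 epimers) | C[C@H](CCO[Si](C)(C)C(C)(C)C)CC[C@H]1C(C(=O)OC)CC[C@H]2C(C)(C)CCC[C@]12C
F2 | step 9 | methyl 15-[(tert-butyldimethylsilyl)oxy]-8-(phenylselanyl)labdan-17-oate | C[C@H](CCO[Si](C)(C)C(C)(C)C)CC[C@H]1C([Se]c3ccccc3)(C(=O)OC)CC[C@H]2C(C)(C)CCC[C@]12C
F3 | step 9 | selenoxide of F2 | C[C@H](CCO[Si](C)(C)C(C)(C)C)CC[C@H]1C([Se](=O)c3ccccc3)(C(=O)OC)CC[C@H]2C(C)(C)CCC[C@]12C
F4 | step 8 | methyl 2-bromo-2-[bis(2,2,2-trifluoroethoxy)phosphoryl]acetate | COC(=O)C(Br)P(=O)(OCC(F)(F)F)OCC(F)(F)F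
F5 | step 8 | methyl (2E,6S)-2-bromo-8-[(tert-butyldimethylsilyl)oxy]-6-methyloct-2-enoate | COC(=O)/C(Br)=C\CC[C@H](C)CCO[Si](C)(C)C(C)(C)C
F6 | step 8 | 2-[(1S)-2,6,6-trimethylcyclohex-2-en-1-yl]ethylzinc iodide | I[Zn]CC[C@H]1C(C)(C)CCC=C1C
F7 | step 2 | (1S)-2,4,4-trimethylcyclohex-2-en-1-ol | O[C@H]1CCC(C)(C)C=C1C
F8 | step 2 | (1S)-2,4,4-trimethylcyclohex-2-en-1-yl pyridine-2-carboxylate | O=C(O[C@H]1CCC(C)(C)C=C1C)c2ccccn2
F9 | step 2 | (6S)-6-ethenyl-1,5,5-trimethylcyclohex-1-ene | C=C[C@H]1C(C)(C)CCC=C1C
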